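**Retrosynthetic overview**
- Target ⇐ desilylation ⇐ trans-selective α-alkylation (C8–C7 bond) of a β-[aryl(hydroxy)methyl]-γ-butyrolactone with a silyl-protected 4-hydroxy-3-methoxybenzyl bromide.
- That lactone (the target's ring, formed second) ⇐ lactone transposition: a carboxylate displaces a primary mesylate intramolecularly (O–C9′ bond).
- Its precursor, a γ-aryl lactone acid (ring formed first, later opened) ⇐ catalytic enantioselective hydrolactonisation of an (E)-arylidenesuccinic acid. This key step makes the benzylic C7′–O bond and sets C7′ and C8′.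
- (E)-Arylidenesuccinic acid ⇐ Stobbe condensation of an aryl aldehyde with a succinic diester.

Assumption: C7′, C8′, C9′ are the CH(OH), ring CH and OCH2 carbons on the 3,4-dimethoxyphenyl side; C7, C8, C9 are the benzylic CH2, ring CH and C=O carbons on the 4-hydroxy-3-methoxyphenyl side.
Assumption: "IDPi acid" in step 2 is the imidodiphosphorimidate HN[P(=NSO2CF3)(O2R*)]2, each O2R* being the same enantiomer of 3,3′-bis[3,5-bis(trifluoromethyl)phenyl]-1,1′-binaphthalene-2,2′-diolate; its sense of induction is untested, so the first run settles the choice of hand.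

**Step 1**
Reactants: 1 3,4-dimethoxybenzaldehyde (veratraldehyde); 2 dimethyl succinate
Product: 4 (E)-2-(3,4-dimethoxybenzylidene)succinic acid, via Stobbe half-ester sodium salt 3 (not isolated)
Conditions: NaOMe (1.5 equiv), MeOH, reflux; then aq NaOH, reflux; then HCl to pH 1, crystallise
Reagents that add atoms: sodium methoxide, [Na+].[O-]C (the sodium of 3 only); sodium hydroxide, [Na+].[OH-] (one carboxyl oxygen of 4)
Why: Stobbe condensation (aldol addition, lactonisation, E1cB ring opening) gives the half-ester with the aryl group cis to the CH2CO2Na arm, and saponification in the same pot gives the crystalline (E)-diacid; no stereocentre is formed.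

**Step 2**
Reactants: 4 (E)-2-(3,4-dimethoxybenzylidene)succinic acid
Product: 5 (2S,3S)-2-(3,4-dimethoxyphenyl)-5-oxotetrahydrofuran-3-carboxylic acid (aryl and CO2H trans)
Conditions: IDPi acid (5 mol %; the enantiomer that gives (2S,3S)-5), CHCl3/1,1,1,3,3,3-hexafluoropropan-2-ol 9:1, 0 °C → rt; one recrystallisation
Reagents that add atoms: none
Why: Proposed new method: the confined, strongly acidic chiral Brønsted acid protonates the conjugated carboxyl group of 4, the p-alkoxy-stabilised benzylic cation is held as a chiral contact ion pair and captured on one face by the CH2CO2H arm that already sits cis to the aryl group (C7′–O bond, catalyst-controlled), C8′ is protonated within the same ion pair, and the 2,3-trans acid is the thermodynamic outcome because any cis lactone re-ionises at the benzylic C–O bond and recloses trans without touching C8′; the closest known reaction types are chiral Brønsted-acid-catalysed asymmetric hydrolactonisation of unsaturated acids and the classical racemic mineral-acid cyclisation of arylitaconic acids to paraconic acids.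

**Step 3**
Reactants: 5 (2S,3S)-2-(3,4-dimethoxyphenyl)-5-oxotetrahydrofuran-3-carboxylic acid
Product: 6 (4R,5S)-5-(3,4-dimethoxyphenyl)-4-(hydroxymethyl)dihydrofuran-2(3H)-one
Conditions: BH3·SMe2 (2 equiv), THF, 0 °C → rt; MeOH quench
Reagents that add atoms: none
Why: Chemoselective borane reduction of a carboxylic acid beside a γ-lactone (standard for paraconic acids); no stereocentre is touched, and the C8′ descriptor changes from S to R only because the substituent priorities change.

**Step 4**
Reactants: 6 (4R,5S)-5-(3,4-dimethoxyphenyl)-4-(hydroxymethyl)dihydrofuran-2(3H)-one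
Product: 9 (R)-4-[(S)-(3,4-dimethoxyphenyl)(hydroxy)methyl]dihydrofuran-2(3H)-one, via lactone mesylate 7 (not isolated), via ring-opened lithium carboxylate 8 (not isolated)
Conditions: MsCl, Et3N, CH2Cl2, 0 °C; then LiOH (1.05 equiv), THF/H2O, 0 → 40 °C
Reagents that add atoms: lithium hydroxide, [Li+].[OH-] (the lithium of 8 and one lactone oxygen of 9); methanesulfonyl chloride, CS(=O)(=O)Cl (its CH3SO2 group is carried in 7 and 8 only)
Why: Lactone transposition by intramolecular carboxylate O-alkylation: the only free hydroxyl is mesylated, one equivalent of hydroxide opens the γ-aryl lactone by acyl–oxygen cleavage (C7′ keeps its S configuration), and the freed carboxylate displaces the primary mesylate irreversibly (5-exo-tet), which avoids the unfavourable acyl-transfer equilibrium between the two γ-lactones.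

**Step 5**
Reactants: 10 4-hydroxy-3-methoxybenzaldehyde (vanillin)
Product: 11 4-(tert-butyldimethylsilyloxy)-3-methoxybenzaldehyde
Conditions: TBSCl, imidazole, DMF, rt
Reagents that add atoms: tert-butyldimethylsilyl chloride, CC(C)(C)[Si](C)(C)Cl
Why: Imidazole-mediated silylation of the phenol gives a fluoride-labile ether that survives enolate chemistry.

**Step 6**
Reactants: 11 4-(tert-butyldimethylsilyloxy)-3-methoxybenzaldehyde
Product: 12 [4-(tert-butyldimethylsilyloxy)-3-methoxyphenyl]methanol
Conditions: NaBH4, MeOH, 0 °C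
Reagents that add atoms: none
Why: Borohydride reduction of the aryl aldehyde; the aryl silyl ether is stable in cold methanol.

**Step 7**
Reactants: 12 [4-(tert-butyldimethylsilyloxy)-3-methoxyphenyl]methanol
Product: 13 4-(tert-butyldimethylsilyloxy)-3-methoxybenzyl bromide
Conditions: CBr4, PPh3, CH2Cl2, 0 °C
Reagents that add atoms: carbon tetrabromide, BrC(Br)(Br)Br
Why: Appel bromination runs under neutral conditions, so the aryl silyl ether stays intact.

**Step 8**
Reactants: 9 (R)-4-[(S)-(3,4-dimethoxyphenyl)(hydroxy)methyl]dihydrofuran-2(3H)-one; 13 4-(tert-butyldimethylsilyloxy)-3-methoxybenzyl bromide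
Product: 15 (3R,4R)-3-[4-(tert-butyldimethylsilyloxy)-3-methoxybenzyl]-4-[(S)-(3,4-dimethoxyphenyl)(hydroxy)methyl]dihydrofuran-2(3H)-one, via dilithium alkoxide enolate 14 (not isolated)
Conditions: lithium diisopropylamide (2.3 equiv, commercial solution), THF, −78 °C; then 13, DMPU, −78 → −40 °C; AcOH quench
Reagents that add atoms: lithium diisopropylamide, [Li+].CC(C)[N-]C(C)C (the lithium of 14 only; no reagent atom remains in 15)
Why: Enolate alkylation of the hydroxy-lactone dianion occurs anti to the bulky C8′ substituent and sets C8 as R with the usual trans selectivity of β-substituted γ-butyrolactone enolates, while the lithium alkoxide is too unreactive at −78 °C to be O-benzylated or to transfer the acyl group.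

**Step 9**
Reactants: 15 (3R,4R)-3-[4-(tert-butyldimethylsilyloxy)-3-methoxybenzyl]-4-[(S)-(3,4-dimethoxyphenyl)(hydroxy)methyl]dihydrofuran-2(3H)-one
Product: 16 (3R,4R)-4-[(S)-(3,4-dimethoxyphenyl)(hydroxy)methyl]-3-(4-hydroxy-3-methoxybenzyl)dihydrofuran-2(3H)-one
Conditions: Bu4NF, AcOH, THF, 0 °C
Reagents that add atoms: none
Why: Fluoride cleavage of the aryl silyl ether, buffered with acetic acid so the free 7′-hydroxy lactone never meets base (no acyl migration, no epimerisation, no acid-induced cyclisation).

**Compound list**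
1 | 3,4-dimethoxybenzaldehyde (veratraldehyde) | COc1ccc(C=O)cc1OC | starting material
2 | dimethyl succinate | COC(=O)CCC(=O)OC | starting material
3 | sodium (E)-4-(3,4-dimethoxyphenyl)-3-(methoxycarbonyl)but-3-enoate (Stobbe half-ester salt, not isolated) | COC(=O)/C(=C/c1ccc(OC)c(OC)c1)CC(=O)[O-].[Na+] | intermediate
4 | (E)-2-(3,4-dimethoxybenzylidene)succinic acid | OC(=O)/C(=C/c1ccc(OC)c(OC)c1)CC(=O)O | intermediate
5 | (2S,3S)-2-(3,4-dimethoxyphenyl)-5-oxotetrahydrofuran-3-carboxylic acid | O=C1C[C@H](C(=O)O)[C@@H](c2ccc(OC)c(OC)c2)O1 | intermediate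
6 | (4R,5S)-5-(3,4-dimethoxyphenyl)-4-(hydroxymethyl)dihydrofuran-2(3H)-one | O=C1C[C@H](CO)[C@@H](c2ccc(OC)c(OC)c2)O1 | intermediate
7 | [(2S,3R)-2-(3,4-dimethoxyphenyl)-5-oxotetrahydrofuran-3-yl]methyl methanesulfonate (not isolated) | O=C1C[C@H](COS(C)(=O)=O)[C@@H](c2ccc(OC)c(OC)c2)O1 | intermediate
8 | lithium (3R,4S)-4-(3,4-dimethoxyphenyl)-4-hydroxy-3-[(methylsulfonyloxy)methyl]butanoate (not isolated) | [Li+].[O-]C(=O)C[C@H](COS(C)(=O)=O)[C@H](O)c1ccc(OC)c(OC)c1 | intermediate
9 | (R)-4-[(S)-(3,4-dimethoxyphenyl)(hydroxy)methyl]dihydrofuran-2(3H)-one | O=C1C[C@H](CO1)[C@H](O)c1ccc(OC)c(OC)c1 | intermediate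
10 | 4-hydroxy-3-methoxybenzaldehyde (vanillin) | COc1cc(C=O)ccc1O | starting material
11 | 4-(tert-butyldimethylsilyloxy)-3-methoxybenzaldehyde | COc1cc(C=O)ccc1O[Si](C)(C)C(C)(C)C | intermediate
12 | [4-(tert-butyldimethylsilyloxy)-3-methoxyphenyl]methanol | COc1cc(CO)ccc1O[Si](C)(C)C(C)(C)C | intermediate
13 | 4-(tert-butyldimethylsilyloxy)-3-methoxybenzyl bromide | COc1cc(CBr)ccc1O[Si](C)(C)C(C)(C)C | intermediate
14 | dilithium (R)-4-[(S)-(3,4-dimethoxyphenyl)(oxido)methyl]-4,5-dihydrofuran-2-olate (not isolated) | [Li+].[Li+].[O-]C1=C[C@H](CO1)[C@H]([O-])c1ccc(OC)c(OC)c1 | intermediate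
15 | (3R,4R)-3-[4-(tert-butyldimethylsilyloxy)-3-methoxybenzyl]-4-[(S)-(3,4-dimethoxyphenyl)(hydroxy)methyl]dihydrofuran-2(3H)-one | COc1cc(C[C@H]2C(=O)OC[C@@H]2[C@H](O)c2ccc(OC)c(OC)c2)ccc1O[Si](C)(C)C(C)(C)C | intermediate
16 | (3R,4R)-4-[(S)-(3,4-dimethoxyphenyl)(hydroxy)methyl]-3-(4-hydroxy-3-methoxybenzyl)dihydrofuran-2(3H)-one | COc1cc(C[C@H]2C(=O)OC[C@@H]2[C@H](O)c2ccc(OC)c(OC)c2)ccc1O | target

**Step count**
Total: 9 steps. Longest linear sequence: 6 steps (1, 2, 3, 4, 8, 9).

**Three steps most likely to fail**

Step 2 (the proposed new step) is the main risk. The push–pull alkene of 4 is only weakly basic, the diacid dissolves poorly in non-basic media, and both the level and the sense of induction are untested. The fallback uses known chemistry and sets out from 4. Asymmetric hydrogenation with [Rh(cod)2]BF4 and a chiral bisphosphine such as Me-DuPhos (H2, MeOH; the ligand antipode that gives the R acid) leads to (R)-2-(3,4-dimethoxybenzyl)succinic acid F1. Oxidative benzylic lactonisation of F1 with K2S2O8 and catalytic CuCl2 in aqueous MeCN at 80 °C follows; the CH2CO2H arm traps the benzylic cation trans to the neighbouring carboxyl group. This comes back to the route at 5.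

Step 4 is the second risk. Hydroxide could attack the mesylate or cause elimination instead of opening the lactone, and any excess hydroxide would reopen 9 and let the two lactones equilibrate towards 6. The fallback sets out from 6. Saponification with NaOH (1.1 equiv) in aqueous THF gives sodium (3R,4S)-4-(3,4-dimethoxyphenyl)-4-hydroxy-3-(hydroxymethyl)butanoate F2. Cold acidification to pH 4 with dilute HCl and extraction give (3R,4S)-4-(3,4-dimethoxyphenyl)-4-hydroxy-3-(hydroxymethyl)butanoic acid F3, which is used at once. Mitsunobu closure (PPh3, diisopropyl azodicarboxylate, THF, 0 °C) activates only the unhindered primary alcohol, and the carboxyl group displaces it. This comes back to the route at 9.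

Step 8 is the third risk. Dianion formation may be incomplete, the alkoxide may be O-benzylated, or acyl transfer may occur on warming. The fallback sets out from 9. Silylation of the benzylic alcohol (TBSOTf, 2,6-lutidine, CH2Cl2, −78 °C) gives (R)-4-[(S)-(tert-butyldimethylsilyloxy)(3,4-dimethoxyphenyl)methyl]dihydrofuran-2(3H)-one F4. Alkylation of its mono-enolate (LiN(SiMe3)2, THF, −78 °C, then 13) gives (3R,4R)-4-[(S)-(tert-butyldimethylsilyloxy)(3,4-dimethoxyphenyl)methyl]-3-[4-(tert-butyldimethylsilyloxy)-3-methoxybenzyl]dihydrofuran-2(3H)-one F5. Removal of both silyl groups with Bu4NF/AcOH in THF at rt comes back to the route at 16.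

**Further compounds**
F1 | step 2 | (R)-2-(3,4-dimethoxybenzyl)succinic acid | OC(=O)C[C@H](C(=O)O)Cc1ccc(OC)c(OC)c1
F2 | step 4 | sodium (3R,4S)-4-(3,4-dimethoxyphenyl)-4-hydroxy-3-(hydroxymethyl)butanoate | [Na+].[O-]C(=O)C[C@H](CO)[C@H](O)c1ccc(OC)c(OC)c1
F3 | step 4 | (3R,4S)-4-(3,4-dimethoxyphenyl)-4-hydroxy-3-(hydroxymethyl)butanoic acid | OC(=O)C[C@H](CO)[C@H](O)c1ccc(OC)c(OC)c1
F4 | step 8 | (R)-4-[(S)-(tert-butyldimethylsilyloxy)(3,4-dimethoxyphenyl)methyl]dihydrofuran-2(3H)-one | O=C1C[C@H](CO1)[C@H](O[Si](C)(C)C(C)(C)C)c1ccc(OC)c(OC)c1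
F5 | step 8 | (3R,4R)-4-[(S)-(tert-butyldimethylsilyloxy)(3,4-dimethoxyphenyl)methyl]-3-[4-(tert-butyldimethylsilyloxy)-3-methoxybenzyl]dihydrofuran-2(3H)-one | COc1cc(C[C@H]2C(=O)OC[C@@H]2[C@H](O[Si](C)(C)C(C)(C)C)c2ccc(OC)c(OC)c2)ccc1O[Si](C)(C)C(C)(C)C
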